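## Structural features

The target is the C3a-O-stearate of a 2,3,4-trisubstituted tetrahydrofuran lignan (lariciresinol skeleton). Besides the two 4-hydroxy-3-methoxyphenyl rings, the only ring is the oxolane O1–C2–C3–C4–C5. C2 carries one aryl group directly, C3 carries the acyloxymethyl carbon C3a, C4 carries the benzylic carbon C4a that leads to the second aryl group, and C5 is an unsubstituted OCH2. The three stereocentres C2 (S), C3 (R) and C4 (R) are contiguous, with the substituents 2,3-trans and 3,4-cis. Three groups are fragile: the C2–O1 bond, a p-hydroxybenzylic ether that ionises in acid and can be hydrogenolysed; the two free phenols, which compete with the primary alcohol in any acylation; and the long-chain ester, which would not survive methoxide, hydride or organometallic reagents and must therefore be made last. The real difficulty is the 3,4-cis pair of one-carbon arms next to a 2,3-trans pair, in one absolute configuration, with the two arms ending differently (C3a as an esterified CH2O, C4a as an aryl-bearing CH2). The feature used is that C3a and C4a lie on the same face of adjacent ring carbons, like the two ends of a broken C3a–C4a bond. Re-forming that bond gives a cis-fused cyclobutane on the C3–C4 edge, which is what a ketene delivers to a C3=C4 alkene on the face away from the C2 aryl group.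

## Logic of the disconnections

19 ⇒ 17 + 18. The bond cut is the acyl–oxygen bond on the C3a oxygen. It is the most labile bond and the only link to the C18 chain, so it is formed last. This leaves a commercial acyl donor and an unprotected lignan. The forward step must acylate the one aliphatic hydroxyl of 17 beside two phenols under neutral conditions, which an enzyme can do.

17 ⇒ 16. No skeletal bond is cut; C3a is raised from CH2OH to CO2H because C3a enters the molecule as a carbonyl carbon. The forward step must reduce a carboxylic acid in the presence of free phenols and the C2–O1 ether, which borane does.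

16 ⇒ 15. The two C4a–H bonds are traced back to one C4a–O bond (a benzylic lactone onto C3a), and the two phenolic O–H bonds to O-benzyl ethers. A C4a–O bond allows C4a–aryl to be made by carbonyl addition, and the cis-fused lactone holds the 3,4-cis relation. All three reductive events then fall in one operation. The demand is a hydrogenolysis that cleaves the lactone C4a–O bond but spares C2–O1.

15 ⇒ 11 + 12 (through 13 and 14). The bond cut is C4a–aryl. This puts the second aromatic ring into a simple aryl bromide and leaves 11 with C4a at the aldehyde level. The demand is that the aldehyde next to C4 must not epimerise, so it is handled in its closed lactol–lactone form.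

11 ⇒ 10. Functional-group change only: the C4a aldehyde comes from a CHCl2 group and the C3a lactone carbonyl from a methyl ester. These are the two ends that a haloform-type cleavage produces. The demand is hydrolysis of an unactivated gem-dichloride without base.

10 ⇒ 9. The C3a–C4a bond is re-formed in the retrosynthetic sense. The cis pair of arms becomes a ring fusion, which cannot be anything but cis. The forward step must break only the C(=O)–CCl2 bond and leave C3 untouched.

9 ⇒ 6 + 8 (8 made in the flask from 7). The bonds cut are C3–C3a and C4–C4a. Two C–C bonds, one ring and two stereocentres are removed at once, leaving a monocyclic alkene with one stereocentre and a two-carbon unit. The forward step needs addition anti to the C2 aryl group, which 6 enforces, and the orientation with the carbonyl on C3, which 6 does not enforce. No spectator group on this skeleton would bias the orientation at acceptable cost. Two measures are therefore built in: the ketene is generated with ZnCl2 sequestered, because 6 is an allylic, p-alkoxybenzylic ether, and the other regioisomer is channelled to 17 by a mirror sequence (see the risks). The benzyl ether of 6 is kept because it is inert to every reagent up to 15 and is removed in the same hydrogenolysis that makes the C4a methylene.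

6 ⇒ 4 + 5. The bond cut is C2–aryl, at the only stereocentre of 6. A catalytic asymmetric Heck arylation makes exactly this bond from an achiral commercial enol ether and an aryl triflate. The demand is enantiocontrol and no migration of the double bond.

4 ⇒ 3 ⇒ 1 (through 2). The triflate S–O bond is cut, then the aryl C–O bond is traced back to aryl–CHO. The commercial aldehyde already has the right substitution pattern. The oxidative aryl migration needs the electron-rich ring, which the benzyl ether provides and survives.

## Other disconnections considered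

Alternative 1: The cut is at O1–C5 and C5–C4, with C5 supplied as carbon monoxide at the lactone oxidation level.
- Forward key step: the homopropargylic alcohol A2, which already carries C2 and C3 with their substituents, would be cyclocarbonylated with PdCl2(PPh3)2, SnCl2 and CO. The C2 hydroxyl and CO form an alkoxycarbonylpalladium unit that adds syn across the alkyne and is protonated, closing the five-membered ring to the (E)-benzylidene lactone A1. Hydrogenation anti to the C3 arm would then set C4, followed by reduction of the lactone carbonyl to CH2, desilylation, acylation and debenzylation.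
- In its favour: every carbon is placed unambiguously, so there is no regiochemical question; on this point it is better than the ketene plan. The E geometry follows from syn addition. The primary alcohol is already singled out as a silyl ether, so the stearate could be introduced chemically, which is also better than relying on an enzyme.
- Against it here: this carbonylation is best established for terminal alkynes, and an aryl-substituted internal alkyne should be much less willing. The electron-rich benzylic alcohol would sit in a Lewis-acidic tin/palladium medium. The anti C2/C3 relation must be built beforehand in an acyclic precursor. C4 is set only by a facial preference in a hydrogenation. The lactone-to-ether reduction needs Lewis acid and silane next to the ionisable C2–O1 bond.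
- Comparison: structurally, the ketene plan makes 3,4-cis a necessity of ring fusion, whereas A1 makes it an expectation. Mechanistically, both key steps have precedent in their reaction class. In step count the two should be about equal (roughly a dozen steps once A2 and the two-stage lactone reduction are counted).

Alternative 2: The cuts are C4–C4a and C2–C3, both made in one flask on the chiral butenolide A4.
- Forward key step: the lithiated dithiane A5 would add to the β-carbon of A4 anti to the menthyloxy group, and the lactone enolate would be trapped by aldehyde 1 anti to the new substituent, giving adduct A3 without closing a ring. Reduction of the lactone and acetal to a triol, nickel desulfurisation (C4a becomes CH2) and acid-mediated closure of C2–O1 would follow. The trans lactone maps onto the 3,4-cis tetrahydrofuran.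
- In its favour: three components, two C–C bonds and the whole carbon skeleton in one step. The C3/C4 relation comes from well-understood anti additions, the absolute configuration from a crystalline auxiliary. There is no regiochemical ambiguity and no benzylic C–O hydrogenolysis at C4a. In convergence, regiochemical security and probably step count (about eight or nine) this plan is the better one.
- Against it here: the auxiliary is stoichiometric and ends as waste. C2 forms as carbinol epimers and its configuration depends on a later, thermodynamically controlled benzylic cyclisation. Nickel desulfurisation has to be run next to benzyl ethers and a benzylic oxygen.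
- Comparison: the chosen plan sets C2 first with a catalyst and lets it control C3 and C4 through a concerted cycloaddition. The route through A3 sets C3/C4 first by ionic additions and C2 last by equilibration. Both are mechanistically sound, and the alternative is the shorter.

Alternative 3: The cut is at O1–C2 and C2–C3; C2 with its aryl group is inserted as a carbene into an O–C bond of the cis-2,3-disubstituted oxetane A7.
- Forward key step: Rh2(OAc)4 would decompose the aryl diazomethane A8. The carbene forms an oxonium ylide with the oxetane oxygen, and a [1,2] (Stevens) shift of C3 from oxygen to the carbene carbon expands the ring to the tribenzyl ether A6.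
- In its favour: the fully protected skeleton appears in the key step, so after the key step this plan is shorter than the chosen one. The 3,4-cis relation is carried in a small ring where it is easy to secure.
- Against it here: an electron-rich aryl diazomethane is unstable and hazardous, and donor carbenes dimerise readily. The ylide could shift C5 instead of C3. The shift has radical-pair character, so neither retention at C3 nor the configuration of the new C2 is enforced. Enantiopure A7 needs its own multi-step synthesis. Because A6 has all three hydroxyls as benzyl ethers, the phenol/alcohol selectivity problem returns after hydrogenolysis, which is equal to the chosen plan on that point.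
- Comparison: the ketene plan fixes two stereocentres by a concerted addition under substrate control. The carbene plan would form one stereocentre without a controlling element and depends on a stepwise rearrangement. Overall length should not be lower once A7 is counted.

Key step: step 4

Assumption on the Heck step: the (R)-configured tert-butyl phosphinooxazoline is expected to give the (S)-dihydrofuran by analogy with simple aryl triflates; if the sense proves opposite, the (S)-ligand is used.
Assumption on supply: compounds 1 and 12 are taken as catalogue compounds (each is one O-benzylation away from the parent phenol).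

Step 1
Reactants: 1 4-(benzyloxy)-3-methoxybenzaldehyde
Product: 3 4-(benzyloxy)-3-methoxyphenol, via aryl formate 2 (not isolated)
Conditions: mCPBA, CH2Cl2, 25 °C; NaHCO3 wash; then K2CO3 (cat.), MeOH, 25 °C
Reagents that add atoms: 3-chloroperoxybenzoic acid (mCPBA), OOC(=O)c1cccc(Cl)c1
Why: Baeyer–Villiger oxidation with aryl migration (the Dakin outcome; a peracid is used because there is no free phenol for alkaline H2O2) gives formate 2, which is cleaved by methanolysis; the benzyl and methyl ethers are inert to peracid.

Step 2
Reactants: 3 4-(benzyloxy)-3-methoxyphenol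
Product: 4 4-(benzyloxy)-3-methoxyphenyl trifluoromethanesulfonate
Conditions: Tf2O, pyridine, CH2Cl2, 0 °C
Reagents that add atoms: trifluoromethanesulfonic anhydride, O=S(=O)(OS(=O)(=O)C(F)(F)F)C(F)(F)F
Why: O-Sulfonylation of a phenol; the triflate is the leaving group that opens the cationic Heck pathway needed for enantiocontrol.

Step 3
Reactants: 4 4-(benzyloxy)-3-methoxyphenyl trifluoromethanesulfonate; 5 2,3-dihydrofuran
Product: 6 (S)-2-[4-(benzyloxy)-3-methoxyphenyl]-2,5-dihydrofuran
Conditions: Pd2(dba)3 (1.5 mol%), (R)-4-tert-butyl-2-[2-(diphenylphosphanyl)phenyl]-4,5-dihydrooxazole (4 mol%), i-Pr2NEt (2 equiv), 5 (4 equiv), THF, 70 °C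
Reagents that add atoms: none
Why: Asymmetric Heck arylation: oxidative addition of the triflate to zerovalent palladium gives a cationic arylpalladium–P,N complex that inserts the enol ether with the aryl group at C2, the ligand choosing the face (C2 set as S); syn β-hydride elimination towards C4 and fast alkene release from the P,N complex leave the C3=C4 bond unmigrated.

Step 4
Reactants: 6 (S)-2-[4-(benzyloxy)-3-methoxyphenyl]-2,5-dihydrofuran; 7 trichloroacetyl chloride
Product: 9 (1R,4S,5S)-4-[4-(benzyloxy)-3-methoxyphenyl]-7,7-dichloro-3-oxabicyclo[3.2.0]heptan-6-one (carbonyl on the former C3 and CCl2 on the former C4), via dichloroketene 8 (not isolated)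
Conditions: 7 (2 equiv, slow addition), Zn–Cu couple (3 equiv), DME (2 equiv), Et2O, 20 °C; filtration, cold aq. NaHCO3
Reagents that add atoms: none
Why: Zinc reduces 7 to dichloroketene 8, which is trapped as it forms, while DME ties up ZnCl2 so that the allylic, p-alkoxybenzylic ether of 6 is not ionised. The ketene adds to the C3=C4 alkene in a concerted but asynchronous [2+2] cycloaddition, the carbonyl carbon bonding ahead of the CCl2 terminus, which is the known behaviour of dichloroketene towards 2,5-dihydrofuran and cyclopentenes. The four-membered ring is closed by the cycloaddition itself: C3–C3a and C4–C4a form on one face of the cis alkene, so the ring fusion can only be cis. Both new stereocentres, C3 and C4, are set by the C2 stereocentre, whose aryl group shields its own face so that the ketene adds anti to it, placing C3a and C4a cis to each other and trans to the aryl group. Facial selectivity is thus secured by the substrate. Orientation is not, because the two alkene carbons differ only in a remote substituent, so the isomer with the carbonyl on C4 (F1 below) must be expected beside 9. It is separated and used as set out under the risks.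

Step 5
Reactants: 9 (1R,4S,5S)-4-[4-(benzyloxy)-3-methoxyphenyl]-7,7-dichloro-3-oxabicyclo[3.2.0]heptan-6-one
Product: 10 methyl (2S,3S,4R)-2-[4-(benzyloxy)-3-methoxyphenyl]-4-(dichloromethyl)oxolane-3-carboxylate
Conditions: NaOMe (0.2 equiv), MeOH, 0 °C; AcOH quench
Reagents that add atoms: methanol, CO
Why: Haloform-type cleavage: methoxide adds to the strained, electron-poor carbonyl and the tetrahedral intermediate expels the dichloromethyl carbanion, breaking only C3a–C4a; catalytic base, low temperature and short contact avoid epimerisation at C3.

Step 6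
Reactants: 10 methyl (2S,3S,4R)-2-[4-(benzyloxy)-3-methoxyphenyl]-4-(dichloromethyl)oxolane-3-carboxylate
Product: 11 (3aR,6S,6aS)-6-[4-(benzyloxy)-3-methoxyphenyl]-3-hydroxytetrahydro-1H,3H-furo[3,4-c]furan-1-one (cis-fused lactol–lactone, lactol epimers)
Conditions: AgOAc (2.5 equiv), AcOH–H2O–1,4-dioxane, 60 °C, dark
Reagents that add atoms: water, O
Why: Silver-assisted hydrolysis of a gem-dichloride with anchimeric help from the cis ester carbonyl; the aldehyde acid is obtained in its closed lactol–lactone form, whose cis ring fusion locks C3 and C4 against epimerisation in the weakly acidic medium.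

Step 7
Reactants: 11 (3aR,6S,6aS)-6-[4-(benzyloxy)-3-methoxyphenyl]-3-hydroxytetrahydro-1H,3H-furo[3,4-c]furan-1-one; 12 1-(benzyloxy)-4-bromo-2-methoxybenzene
Product: 15 (3aR,6S,6aS)-3,6-bis[4-(benzyloxy)-3-methoxyphenyl]tetrahydro-1H,3H-furo[3,4-c]furan-1-one (cis-fused lactone, epimers at C3 of the bicycle, which is C4a), via aryl Grignard reagent 13 (not isolated), via hydroxy acid 14 (not isolated)
Conditions: 12, Mg, THF, 40 °C (13, 2.5 equiv); 11, THF, −78 to 0 °C; then 1 M HCl, 25 °C
Reagents that add atoms: none
Why: Grignard addition to a masked aldehyde acid: the first equivalent of 13 deprotonates the lactol, which opens to the aldehyde carboxylate, the second adds to the aldehyde to form C4a–aryl, and acidification lactonises 14 to the cis-fused γ-lactone; the new carbinol centre is uncontrolled and is erased in step 8.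

Step 8
Reactants: 15 (3aR,6S,6aS)-3,6-bis[4-(benzyloxy)-3-methoxyphenyl]tetrahydro-1H,3H-furo[3,4-c]furan-1-one
Product: 16 (2S,3S,4R)-4-(4-hydroxy-3-methoxybenzyl)-2-(4-hydroxy-3-methoxyphenyl)oxolane-3-carboxylic acid
Conditions: H2 (1 atm), 10% Pd/C, EtOH–AcOH (20:1), 25 °C, stopped after 3 equiv H2
Reagents that add atoms: none
Why: Hydrogenolysis on palladium: the two aryl benzyl ethers and the lactone C4a–O bond (an acyloxy leaving group on a p-hydroxybenzylic carbon) should cleave much faster than the ether-type C2–O1 bond, so the reaction is followed and stopped; C2, C3 and C4 are not touched.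

Step 9
Reactants: 16 (2S,3S,4R)-4-(4-hydroxy-3-methoxybenzyl)-2-(4-hydroxy-3-methoxyphenyl)oxolane-3-carboxylic acid
Product: 17 (2S,3R,4R)-lariciresinol, [(2S,3R,4R)-2-(4-hydroxy-3-methoxyphenyl)-4-(4-hydroxy-3-methoxybenzyl)oxolan-3-yl]methanol
Conditions: BH3·THF (5 equiv), THF, 0 to 25 °C; MeOH, then H2O
Reagents that add atoms: none
Why: Borane reduces the carboxylic acid through an acyloxyborane far faster than it affects any other group here; the phenols only form borate esters that hydrolyse on work-up, and no stereocentre is involved.

Step 10
Reactants: 17 (2S,3R,4R)-lariciresinol; 18 vinyl stearate (ethenyl octadecanoate)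
Product: 19 [(2S,3R,4R)-2-(4-hydroxy-3-methoxyphenyl)-4-(4-hydroxy-3-methoxybenzyl)oxolan-3-yl]methyl octadecanoate (target)
Conditions: Novozym 435 (immobilised Candida antarctica lipase B), 18 (3 equiv), 2-methylbutan-2-ol, 4 Å molecular sieves, 45 °C
Reagents that add atoms: none
Why: Lipase-catalysed transesterification with an irreversible acyl donor; the serine hydrolase acylates the primary aliphatic hydroxyl and does not accept phenols as nucleophiles, so no protecting group is needed and the labile ester is made last under neutral conditions.

Compound list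

1 | 4-(benzyloxy)-3-methoxybenzaldehyde | O=Cc1ccc(OCc2ccccc2)c(OC)c1 | starting material
2 | 4-(benzyloxy)-3-methoxyphenyl formate | O=COc1ccc(OCc2ccccc2)c(OC)c1 | intermediate
3 | 4-(benzyloxy)-3-methoxyphenol | Oc1ccc(OCc2ccccc2)c(OC)c1 | intermediate
4 | 4-(benzyloxy)-3-methoxyphenyl trifluoromethanesulfonate | COc1cc(OS(=O)(=O)C(F)(F)F)ccc1OCc1ccccc1 | intermediate
5 | 2,3-dihydrofuran | C1=COCC1 | starting material
6 | (S)-2-[4-(benzyloxy)-3-methoxyphenyl]-2,5-dihydrofuran | C1=CCO[C@@H]1c1ccc(OCc2ccccc2)c(OC)c1 | intermediate
7 | trichloroacetyl chloride | ClC(=O)C(Cl)(Cl)Cl | starting material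
8 | dichloroketene | ClC(Cl)=C=O | intermediate
9 | (1R,4S,5S)-4-[4-(benzyloxy)-3-methoxyphenyl]-7,7-dichloro-3-oxabicyclo[3.2.0]heptan-6-one | O=C2[C@H]1[C@@H](C2(Cl)Cl)CO[C@@H]1c1ccc(OCc3ccccc3)c(OC)c1 | intermediate
10 | methyl (2S,3S,4R)-2-[4-(benzyloxy)-3-methoxyphenyl]-4-(dichloromethyl)oxolane-3-carboxylate | COC(=O)[C@H]1[C@@H](C(Cl)Cl)CO[C@@H]1c1ccc(OCc2ccccc2)c(OC)c1 | intermediate
11 | (3aR,6S,6aS)-6-[4-(benzyloxy)-3-methoxyphenyl]-3-hydroxytetrahydro-1H,3H-furo[3,4-c]furan-1-one (lactol epimers) | O=C1[C@H]2[C@@H](C(O)O1)CO[C@@H]2c1ccc(OCc3ccccc3)c(OC)c1 | intermediate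
12 | 1-(benzyloxy)-4-bromo-2-methoxybenzene | COc1cc(Br)ccc1OCc1ccccc1 | starting material
13 | [4-(benzyloxy)-3-methoxyphenyl]magnesium bromide | COc1cc([Mg]Br)ccc1OCc1ccccc1 | intermediate
14 | (2S,3S,4R)-2-[4-(benzyloxy)-3-methoxyphenyl]-4-{[4-(benzyloxy)-3-methoxyphenyl](hydroxy)methyl}oxolane-3-carboxylic acid (carbinol epimers) | OC(=O)[C@H]1[C@@H](C(O)c2ccc(OCc3ccccc3)c(OC)c2)CO[C@@H]1c1ccc(OCc2ccccc2)c(OC)c1 | intermediate
15 | (3aR,6S,6aS)-3,6-bis[4-(benzyloxy)-3-methoxyphenyl]tetrahydro-1H,3H-furo[3,4-c]furan-1-one (C3 epimers) | O=C1[C@H]2[C@@H](C(c3ccc(OCc4ccccc4)c(OC)c3)O1)CO[C@@H]2c1ccc(OCc2ccccc2)c(OC)c1 | intermediate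
16 | (2S,3S,4R)-4-(4-hydroxy-3-methoxybenzyl)-2-(4-hydroxy-3-methoxyphenyl)oxolane-3-carboxylic acid | OC(=O)[C@H]1[C@@H](Cc2ccc(O)c(OC)c2)CO[C@@H]1c1ccc(O)c(OC)c1 | intermediate
17 | [(2S,3R,4R)-2-(4-hydroxy-3-methoxyphenyl)-4-(4-hydroxy-3-methoxybenzyl)oxolan-3-yl]methanol (lariciresinol) | OC[C@H]1[C@@H](Cc2ccc(O)c(OC)c2)CO[C@@H]1c1ccc(O)c(OC)c1 | intermediate
18 | vinyl stearate (ethenyl octadecanoate) | CCCCCCCCCCCCCCCCCC(=O)OC=C | starting material
19 | [(2S,3R,4R)-2-(4-hydroxy-3-methoxyphenyl)-4-(4-hydroxy-3-methoxybenzyl)oxolan-3-yl]methyl octadecanoate | CCCCCCCCCCCCCCCCCC(=O)OC[C@H]1[C@@H](Cc2ccc(O)c(OC)c2)CO[C@@H]1c1ccc(O)c(OC)c1 | target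

Total step count: 10 (the Grignard reagent 13 is made and used inside step 7). Longest linear sequence: 10 steps, from 1 to 19.

Least certain steps

Risk at step 4 (key step). The most likely failure is loss of orientational control: the carbonyl carbon bonds to C4 as readily as to C3, because on the face anti to the aryl group the two alkene carbons are sterically and electronically almost alike. Lewis-acid opening of the ether by ZnCl2 is the second concern and is the reason for DME. The fallback sets out from 6 and rejoins the route at 17; it turns the other regioisomer into product by a mirror sequence in which the ester carbon, not the dichloromethyl carbon, receives the aryl group.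
- The cycloaddition is run as in step 4 and the regioisomeric dichlorocyclobutanone F1 is separated from 9.
- NaOMe (cat.) in MeOH at 0 °C should open it to the methyl ester F2, with CO2Me on C4 and CHCl2 on C3.
- AgOAc in aqueous AcOH should give the lactol–lactone F3.
- NaBH4 (EtOH, 0 °C, then 1 M HCl) reduces the masked aldehyde and closes the cis-fused lactone F4, whose carbonyl carbon is C4a.
- One equivalent of 13 at −78 °C in THF adds once to the lactone to give the hydroxy ketone F5 (in equilibrium with its cyclic hemiketal).
- Hydrogenation over 10% Pd/C in EtOH–AcOH reduces the electron-rich aryl ketone to the methylene and removes both benzyl groups, giving 17.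

Risk at step 6. The most likely failure is incomplete ionisation of the unactivated dichloromethyl group, with epimerisation at C4 through the open aldehyde if the conditions are forced. The fallback sets out from 9 and rejoins at 11; it replaces the haloform opening and hydrolysis by oxidative cleavage of the same C3a–C4a bond.
- Zn, NH4Cl, MeOH at 25 °C removes both chlorines to give the cyclobutanone F6.
- LiN(i-Pr)2 then Me3SiCl (THF, −78 °C) gives the silyl enol ether F7 on the methylene side, bridgehead enolisation being disfavoured.
- Ozonolysis (O3, CH2Cl2–MeOH, −78 °C, then Me2S) cleaves the C3a=C4a double bond to the C4a aldehyde and the C3a silyl ester, which closes to 11 on mildly acidic work-up.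

Risk at step 8. The most likely failure is over-reduction: hydrogenolysis running on from the lactone C4a–O bond to the C2–O1 ether (ring opening), since both are electron-rich benzylic C–O bonds. The fallback sets out from 11 and rejoins at 17; it makes the C4a–O cleavage chemospecific through a quinone methide that only the C4a aryl group can form.
- The catalogue silyl ether tert-butyl(4-bromo-2-methoxyphenoxy)dimethylsilane F8 is converted (Mg, THF) into the Grignard reagent F9, which is used in place of 13 under the conditions of step 7 and gives the lactone F10 (silyl ether on the C4a aryl, benzyl ether on the C2 aryl).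
- Bu4NF with NaBH4 (THF–MeOH, 0 °C) frees the phenoxide, which expels the lactone carboxylate by 1,6-elimination to the quinone methide F11 (not isolated); hydride adds at C4a to give the acid F12.
- BH3·THF gives the alcohol F13.
- A short hydrogenolysis (H2, 10% Pd/C, EtOAc) of the single aryl benzyl ether gives 17.

Risk at step 3. The most likely failure is slow oxidative addition of the electron-rich triflate, with erosion of enantioselectivity or partial double-bond migration over the long reaction time. The fallback sets out from 1 and rejoins at 6; it builds the ring by metathesis and takes the configuration from an enzymatic resolution.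
- Vinylmagnesium bromide (THF, 0 °C) gives the racemic allylic alcohol F14.
- Acetylation with Burkholderia cepacia lipase and vinyl acetate (t-BuOMe, 30 °C) should consume the (R)-enantiomer as the acetate F16 and leave the (S)-alcohol F15.
- NaH and allyl bromide (THF, 0 °C) give the allyl ether F17.
- Ring-closing metathesis with the second-generation Grubbs catalyst RuCl2(=CHPh)(PCy3)(H2IMes) (CH2Cl2, 40 °C) closes the 2,5-dihydrofuran 6.

Risk at step 10. The most likely failure is slow or incomplete enzymatic acylation of the β-branched primary alcohol, which sits next to two bulky ring substituents. The fallback sets out from 17 and rejoins at 19; it replaces enzymatic selectivity by exhaustive acylation and chemoselective deacylation.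
- Stearoyl chloride (3.5 equiv), pyridine and DMAP in CH2Cl2 give the tristearate F18.
- Pyrrolidine (2.2 equiv, CH2Cl2, 0 °C) cleaves the two aryl esters by aminolysis, aryl esters being far better acyl donors than the alkyl ester, and leaves 19.

## Further compounds

F1 | step 4 | (1S,2S,5R)-2-[4-(benzyloxy)-3-methoxyphenyl]-7,7-dichloro-3-oxabicyclo[3.2.0]heptan-6-one | ClC2(Cl)[C@H]1[C@@H](C2=O)CO[C@@H]1c1ccc(OCc3ccccc3)c(OC)c1
F2 | step 4 | methyl (3R,4S,5S)-5-[4-(benzyloxy)-3-methoxyphenyl]-4-(dichloromethyl)oxolane-3-carboxylate | ClC(Cl)[C@H]1[C@@H](C(=O)OC)CO[C@@H]1c1ccc(OCc2ccccc2)c(OC)c1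
F3 | step 4 | (3aS,4S,6aR)-4-[4-(benzyloxy)-3-methoxyphenyl]-3-hydroxytetrahydro-1H,3H-furo[3,4-c]furan-1-one (lactol epimers) | OC2[C@H]1[C@@H](C(=O)O2)CO[C@@H]1c1ccc(OCc3ccccc3)c(OC)c1
F4 | step 4 | (3aR,4S,6aR)-4-[4-(benzyloxy)-3-methoxyphenyl]tetrahydro-1H,3H-furo[3,4-c]furan-1-one | O2C[C@H]1[C@@H](C2=O)CO[C@@H]1c1ccc(OCc3ccccc3)c(OC)c1
F5 | step 4 | [4-(benzyloxy)-3-methoxyphenyl][(3R,4R,5S)-5-[4-(benzyloxy)-3-methoxyphenyl]-4-(hydroxymethyl)oxolan-3-yl]methanone | OC[C@H]1[C@@H](C(=O)c2ccc(OCc3ccccc3)c(OC)c2)CO[C@@H]1c1ccc(OCc2ccccc2)c(OC)c1
F6 | step 6 | (1R,4S,5S)-4-[4-(benzyloxy)-3-methoxyphenyl]-3-oxabicyclo[3.2.0]heptan-6-one | O=C2[C@H]1[C@@H](C2)CO[C@@H]1c1ccc(OCc3ccccc3)c(OC)c1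
F7 | step 6 | trimethyl{[(1S,2S,5R)-2-[4-(benzyloxy)-3-methoxyphenyl]-3-oxabicyclo[3.2.0]hept-6-en-7-yl]oxy}silane | C[Si](C)(C)OC=2[C@H]1[C@@H](C=2)CO[C@@H]1c1ccc(OCc3ccccc3)c(OC)c1
F8 | step 8 | tert-butyl(4-bromo-2-methoxyphenoxy)dimethylsilane | COc1cc(Br)ccc1O[Si](C)(C)C(C)(C)C
F9 | step 8 | {4-[(tert-butyldimethylsilyl)oxy]-3-methoxyphenyl}magnesium bromide | COc1cc([Mg]Br)ccc1O[Si](C)(C)C(C)(C)C
F10 | step 8 | (3aR,6S,6aS)-6-[4-(benzyloxy)-3-methoxyphenyl]-3-{4-[(tert-butyldimethylsilyl)oxy]-3-methoxyphenyl}tetrahydro-1H,3H-furo[3,4-c]furan-1-one (C3 epimers) | O=C1[C@H]2[C@@H](C(c3ccc(O[Si](C)(C)C(C)(C)C)c(OC)c3)O1)CO[C@@H]2c1ccc(OCc2ccccc2)c(OC)c1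
F11 | step 8 | (2S,3S,4R)-2-[4-(benzyloxy)-3-methoxyphenyl]-4-[(3-methoxy-4-oxocyclohexa-2,5-dien-1-ylidene)methyl]oxolane-3-carboxylic acid (not isolated) | OC(=O)[C@H]1[C@@H](C=C2C=C(OC)C(=O)C=C2)CO[C@@H]1c1ccc(OCc2ccccc2)c(OC)c1
F12 | step 8 | (2S,3S,4R)-2-[4-(benzyloxy)-3-methoxyphenyl]-4-(4-hydroxy-3-methoxybenzyl)oxolane-3-carboxylic acid | OC(=O)[C@H]1[C@@H](Cc2ccc(O)c(OC)c2)CO[C@@H]1c1ccc(OCc2ccccc2)c(OC)c1
F13 | step 8 | [(2S,3R,4R)-2-[4-(benzyloxy)-3-methoxyphenyl]-4-(4-hydroxy-3-methoxybenzyl)oxolan-3-yl]methanol | OC[C@H]1[C@@H](Cc2ccc(O)c(OC)c2)CO[C@@H]1c1ccc(OCc2ccccc2)c(OC)c1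
F14 | step 3 | rac-1-[4-(benzyloxy)-3-methoxyphenyl]prop-2-en-1-ol | C=CC(O)c1ccc(OCc2ccccc2)c(OC)c1
F15 | step 3 | (S)-1-[4-(benzyloxy)-3-methoxyphenyl]prop-2-en-1-ol | C=C[C@H](O)c1ccc(OCc2ccccc2)c(OC)c1
F16 | step 3 | (R)-1-[4-(benzyloxy)-3-methoxyphenyl]prop-2-en-1-yl acetate | C=C[C@@H](OC(C)=O)c1ccc(OCc2ccccc2)c(OC)c1
F17 | step 3 | (S)-1-(benzyloxy)-2-methoxy-4-[1-(prop-2-en-1-yloxy)prop-2-en-1-yl]benzene | C=CCO[C@@H](C=C)c1ccc(OCc2ccccc2)c(OC)c1
F18 | step 10 | lariciresinol tristearate, [(2S,3R,4R)-2-[3-methoxy-4-(octadecanoyloxy)phenyl]-4-[3-methoxy-4-(octadecanoyloxy)benzyl]oxolan-3-yl]methyl octadecanoate | CCCCCCCCCCCCCCCCCC(=O)OC[C@H]1[C@@H](Cc2ccc(OC(=O)CCCCCCCCCCCCCCCCC)c(OC)c2)CO[C@@H]1c1ccc(OC(=O)CCCCCCCCCCCCCCCCC)c(OC)c1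
A1 | alternative 1 | (3E,4R,5S)-3-[4-(benzyloxy)-3-methoxybenzylidene]-5-[4-(benzyloxy)-3-methoxyphenyl]-4-{[(tert-butyldimethylsilyl)oxy]methyl}oxolan-2-one | CC(C)(C)[Si](C)(C)OC[C@H]1/C(=C\c2ccc(OCc3ccccc3)c(OC)c2)C(=O)O[C@@H]1c1ccc(OCc2ccccc2)c(OC)c1
A2 | alternative 1 | (1S,2R)-1,4-bis[4-(benzyloxy)-3-methoxyphenyl]-2-{[(tert-butyldimethylsilyl)oxy]methyl}but-3-yn-1-ol | CC(C)(C)[Si](C)(C)OC[C@@H](C#Cc1ccc(OCc2ccccc2)c(OC)c1)[C@H](O)c1ccc(OCc2ccccc2)c(OC)c1
A3 | alternative 2 | (3S,4R,5R)-3-{[4-(benzyloxy)-3-methoxyphenyl](hydroxy)methyl}-4-{2-[4-(benzyloxy)-3-methoxyphenyl]-1,3-dithian-2-yl}-5-{[(1R,2S,5R)-2-isopropyl-5-methylcyclohexyl]oxy}oxolan-2-one (carbinol epimers) | O=C1[C@H](C(O)c2ccc(OCc3ccccc3)c(OC)c2)[C@@H](C2(SCCCS2)c2ccc(OCc3ccccc3)c(OC)c2)[C@H](O[C@@H]2C[C@H](C)CC[C@H]2C(C)C)O1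
A4 | alternative 2 | (5R)-5-{[(1R,2S,5R)-2-isopropyl-5-methylcyclohexyl]oxy}furan-2(5H)-one | O=C1C=C[C@H](O[C@@H]2C[C@H](C)CC[C@H]2C(C)C)O1
A5 | alternative 2 | 2-[4-(benzyloxy)-3-methoxyphenyl]-1,3-dithiane | COc1cc(C2SCCCS2)ccc1OCc1ccccc1
A6 | alternative 3 | (2S,3R,4R)-4-[4-(benzyloxy)-3-methoxybenzyl]-2-[4-(benzyloxy)-3-methoxyphenyl]-3-[(benzyloxy)methyl]oxolane | c1ccccc1COC[C@H]1[C@@H](Cc2ccc(OCc3ccccc3)c(OC)c2)CO[C@@H]1c1ccc(OCc2ccccc2)c(OC)c1
A7 | alternative 3 | (2R,3S)-3-[4-(benzyloxy)-3-methoxybenzyl]-2-[(benzyloxy)methyl]oxetane | c1ccccc1COC[C@H]1[C@@H](Cc2ccc(OCc3ccccc3)c(OC)c2)CO1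
A8 | alternative 3 | 1-(benzyloxy)-4-(diazomethyl)-2-methoxybenzene | COc1cc(C=[N+]=[N-])ccc1OCc1ccccc1
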